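**Strategy.** The eight-membered ring is numbered C1 (butenolide α-carbon), C2 (CH carrying the side chain), C3 (CHOAc), C4, C5 (CHCH3), C6 and C7 (cyclopropane CH), C8 (butenolide β-carbon). With a ketone at C3 and an alkene at C7=C8 this ring is a cyclooct-4-enone, the product of a ring-expanding Claisen rearrangement. The precursor is a tetrahydropyran whose oxygen bridges C3 and C7, with an (E)-alkylidene at C3 and an axial butenolide at C7; it is made in the same step by copper-mediated O-alkenylation. Heating forms C1–C2, closes the carbocycle and relays the C7–O configuration to C2. The resulting lactone dienolate later alkylates at C7, building the cyclopropane and restoring the butenolide.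

Key step: step 10

Remarks. Further locants: C9 = cyclopropane CH2 (earlier the CH2OTs carbon on C6), C10 = lactone OCH2, C11 = lactone C=O, C1′ = side-chain CH(CH3). Bpin = 4,4,5,5-tetramethyl-1,3,2-dioxaborolan-2-yl; Ts = 4-methylbenzenesulfonyl. Assumption: (S)-β-methyl-γ-butyrolactone 7 is bought as the single enantiomer (otherwise two steps from monomethyl itaconate by asymmetric hydrogenation and borane reduction).

Step 1
Reactants: 1 (R)-citronellal
Product: 3 (3R)-3,7-dimethyloct-6-en-1-yne, via alkenyl nonaflate 2 (not isolated)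
Conditions: C4F9SO2F, P2-Et phosphazene base, DMF, −20 °C → rt
Reagents that add atoms: none
Why: The aldehyde enolate is O-sulfonylated to the alkenyl nonaflate, which the phosphazene base eliminates in the same pot to the terminal alkyne (sulfonate elimination), the acetylide formed shielding the propargylic stereocenter from deprotonation.

Step 2
Reactants: 3 (3R)-3,7-dimethyloct-6-en-1-yne
Product: 4 (3R)-1-bromo-3,7-dimethyloct-6-en-1-yne
Conditions: NBS, AgNO3 (10 mol %), acetone, rt
Reagents that add atoms: N-bromosuccinimide, O=C1CCC(=O)N1Br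
Why: Silver-catalysed electrophilic bromination of the terminal alkyne C–H, with the trisubstituted alkene inert to NBS in dry acetone.

Step 3
Reactants: 4 (3R)-1-bromo-3,7-dimethyloct-6-en-1-yne
Product: 6 2-[(1Z,3R)-1-bromo-3,7-dimethylocta-1,6-dien-1-yl]-4,4,5,5-tetramethyl-1,3,2-dioxaborolane, via dibromoborane adduct 5 (not isolated)
Conditions: HBBr2·SMe2, CH2Cl2, 0 °C → rt; then pinacol, Et3N, 0 °C
Reagents that add atoms: dibromoborane–dimethyl sulfide, Br[BH-](Br)[S+](C)C; pinacol, CC(C)(O)C(C)(C)O
Why: Brown syn-hydroboration of a 1-bromoalkyne puts boron on the bromine-bearing carbon with H cis to it, which fixes the (Z) geometry; HBBr2·SMe2 should react with the alkyne much faster than with the trisubstituted alkene, and Et3N traps HBr during esterification.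

Step 4
Reactants: 7 (S)-β-methyl-γ-butyrolactone; 8 (4R)-4-benzyl-1,3-oxazolidin-2-one
Product: 11 (4R)-4-benzyl-3-[(3S)-4-iodo-3-methylbutanoyl]-1,3-oxazolidin-2-one, via silyl ester 9 (not isolated), via acid chloride 10 (not isolated)
Conditions: 7, TMSI, CH2Cl2, 40 °C; (COCl)2, DMF (cat.), CH2Cl2, 0 °C → rt; then 8, n-BuLi, THF, −78 °C
Reagents that add atoms: iodotrimethylsilane, C[Si](C)(C)I
Why: TMSI opens the lactone at O–CH2 (SN2) to the iodo silyl ester, oxalyl chloride converts this to the acid chloride under neutral conditions, and the lithiated oxazolidinone is N-acylated, the methyl-bearing stereocenter not being involved.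

Step 5
Reactants: 11 (4R)-4-benzyl-3-[(3S)-4-iodo-3-methylbutanoyl]-1,3-oxazolidin-2-one; 6 (Z)-1-bromoalkenyl boronate
Product: 13 (4R)-4-benzyl-3-[(3R,5Z,7R)-3,7,11-trimethyl-5-Bpin-dodeca-5,10-dienoyl]-1,3-oxazolidin-2-one, via alkylzinc iodide 12 (not isolated)
Conditions: 11, Zn dust (activated with BrCH2CH2Br, TMSCl), THF, 40 °C; then 6, PdCl2(dppf) (5 mol %), THF, 50 °C
Reagents that add atoms: none
Why: Zinc insertion gives an imide-tolerant alkylzinc iodide that undergoes Negishi coupling at the C–Br bond with retention, so the new CH2 is cis to the C1′ branch and the Bpin is kept (no base is present to activate boron).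

Step 6
Reactants: 13 boryl dienoyl imide; 14 furan-3-carbaldehyde
Product: 16 (4R)-4-benzyl-3-{(2S,3R,5Z,7R)-2-[(R)-furan-3-yl(hydroxy)methyl]-3,7,11-trimethyl-5-Bpin-dodeca-5,10-dienoyl}-1,3-oxazolidin-2-one, via trimethylsilyl ether 15 (not isolated)
Conditions: MgCl2 (20 mol %), Et3N, TMSCl, EtOAc, rt; then citric acid, MeOH, rt
Reagents that add atoms: none
Why: Evans MgCl2-catalysed anti-aldol of the chelated (Z)-magnesium enolate with a non-enolisable aldehyde, the aldehyde adding anti to the benzyl group through a boat transition state, which should set the α-carbon (S) and the carbinol (R) in the anti relationship (silylation of the aldolate drives turnover).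

Step 7
Reactants: 16 anti-aldol adduct
Product: 17 (1R,2R,3R,5Z,7R)-1-(furan-3-yl)-2-(hydroxymethyl)-3,7,11-trimethyl-5-Bpin-dodeca-5,10-dien-1-ol
Conditions: LiBH4, MeOH (1 equiv), THF, 0 °C
Reagents that add atoms: none
Why: Reductive cleavage of the N-acyl oxazolidinone to the primary alcohol, which leaves furan, boronate and alkenes untouched.

Step 8
Reactants: 17 diol
Product: 18 [(2R,3R,5Z,7R)-2-[(R)-furan-3-yl(hydroxy)methyl]-3,7,11-trimethyl-5-Bpin-dodeca-5,10-dien-1-yl] 4-methylbenzenesulfonate
Conditions: TsCl, Et3N, Me3N·HCl (cat.), CH2Cl2, 0 °C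
Reagents that add atoms: 4-methylbenzenesulfonyl chloride, Cc1ccc(cc1)S(Cl)(=O)=O
Why: Selective sulfonylation of the primary hydroxyl over the hindered secondary furyl carbinol.

Step 9
Reactants: 18 furyl tosylate
Product: 20 4-[(1R,2R,3R,5Z,7R)-1-hydroxy-3,7,11-trimethyl-5-Bpin-2-(tosyloxymethyl)dodeca-5,10-dien-1-yl]furan-2(5H)-one, via hydroxybutenolide 19 (not isolated)
Conditions: O2, hν, tetraphenylporphyrin (cat.), i-Pr2NEt, CH2Cl2, −78 °C; then NaBH4, EtOH, 0 °C; pH 3 work-up
Reagents that add atoms: dioxygen, O=O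
Why: Singlet oxygen adds [4+2] to the furan (much faster than its ene reaction with the trisubstituted alkene), the hindered base cleaves the endoperoxide at the less hindered C–H (Kornblum–DeLaMare) to the 4-substituted 5-hydroxybutenolide, and NaBH4 reduces its masked aldehyde with relactonisation to the 4-substituted furan-2(5H)-one.

Step 10
Reactants: 20 hydroxy butenolide alkenylboronate
Product: 22 cyclooctenone lactone (C3 ketone; C7=C8 cis in the ring; C1–H; γ-lactone C11(=O)–O–C10H2 across C1/C8; C6 CH2OTs; C1 S, C2 S, C5 R, C6 S, C1′ R), via enol ether 21 (not isolated)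
Conditions: Cu(OAc)2 (2 equiv), Et3N, 4 Å MS, CH2Cl2, air, rt; filtration through basic Al2O3; then PhMe, 140 °C (sealed, base-washed glass)
Reagents that add atoms: none
Why: Copper-promoted oxidative C–O coupling (transmetalation of the alkenyl–boron bond to divalent copper, alkoxide ligation, oxidation to trivalent copper, reductive elimination with retention of alkene geometry) closes the temporary six-membered ring A and gives the (E)-alkylidene enol ether 21, which on heating undergoes a concerted suprafacial [3,3] shift that forms C1–C2, breaks C7–O and so closes the eight-membered carbocycle as a two-carbon ring expansion. The closest known reactions are the Cu(OAc)2/Et3N coupling of alkenyl pinacol boronates with allylic alcohols to allyl vinyl ethers followed by Claisen rearrangement, and the Claisen ring expansion of 2-methylene-6-vinyltetrahydropyrans to cyclooct-4-enones. The rearrangement should pass through a chair-like six-atom array inside a bicyclo[3.3.1]-like transition state, ring A being a chair with the butenolide axial at C7 and the C5 methyl and C6 CH2OTs equatorial. C2 is controlled by two elements: the C7–O stereocenter fixes which enol ether face is attacked, and the (E) geometry places the side chain equatorial, giving the side chain trans to the C5 methyl and cis to C6–CH2OTs as in the target; the transient C1 center follows from the ring-locked butenolide geometry, and the new C7=C8 bond is cis in the ring. The step needs chair over boat topology, which the all-equatorial ring A and the (E) enol ether should secure (a (Z) isomer would put the chain axial and give the C2 epimer), and it needs the β,γ-unsaturated lactone to survive, which is why amine and copper salts are removed before heating.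

Step 11
Reactants: 22 cyclooctenone lactone
Product: 24 C3 acetate of the reduced lactone (C3 R; otherwise as 22), via lithium alkoxide 23 (not isolated)
Conditions: LiBH(s-Bu)3 (L-Selectride), THF, −78 °C; then Ac2O, −78 → 0 °C
Reagents that add atoms: acetic anhydride, CC(=O)OC(C)=O
Why: The bulky hydride is expected to attack the C3 ketone from the face opposite the C2 sec-alkyl branch, giving the C3–O bond cis to the side chain (1,2-induction by the α-substituent), and trapping the alkoxide cold with Ac2O forestalls translactonisation and tosylate displacement.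

Step 12
Reactants: 24 acetate tosylate
Product: 26 target (acetoxycrenulide), via potassium dienolate 25 (not isolated)
Conditions: KN(SiMe3)2 (1.05 equiv), THF, −78 → −20 °C
Reagents that add atoms: none
Why: Deprotonation of the doubly activated C1–H gives the lactone dienolate, whose γ-carbon C7 displaces the tosylate in a 3-exo-tet intramolecular alkylation; the cyclopropane closes on the face already carrying the C6 CH2OTs (cis fusion, C7 follows C6) and the alkene moves into conjugation as C8=C1, whereas α-attack would make C1 quaternary in a bridged ring.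

**Compound list**

1 | (R)-citronellal, (3R)-3,7-dimethyloct-6-enal | O=CC[C@H](C)CCC=C(C)C | starting material
2 | (3R)-3,7-dimethylocta-1,6-dien-1-yl nonafluorobutanesulfonate (E/Z mixture, not isolated) | FC(F)(F)C(F)(F)C(F)(F)C(F)(F)S(=O)(=O)OC=C[C@H](C)CCC=C(C)C | intermediate
3 | (3R)-3,7-dimethyloct-6-en-1-yne | C#C[C@H](C)CCC=C(C)C | intermediate
4 | (3R)-1-bromo-3,7-dimethyloct-6-en-1-yne | BrC#C[C@H](C)CCC=C(C)C | intermediate
5 | [(1Z,3R)-1-bromo-3,7-dimethylocta-1,6-dien-1-yl]dibromoborane–dimethyl sulfide adduct (not isolated) | Br/C(=C\[C@H](C)CCC=C(C)C)[B-](Br)(Br)[S+](C)C | intermediate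
6 | 2-[(1Z,3R)-1-bromo-3,7-dimethylocta-1,6-dien-1-yl]-4,4,5,5-tetramethyl-1,3,2-dioxaborolane | Br/C(B1OC(C)(C)C(C)(C)O1)=C\[C@H](C)CCC=C(C)C | intermediate
7 | (S)-β-methyl-γ-butyrolactone, (4S)-4-methyloxolan-2-one | O=C1C[C@H](C)CO1 | starting material
8 | (4R)-4-benzyl-1,3-oxazolidin-2-one | O=C1N[C@H](Cc2ccccc2)CO1 | starting material
9 | trimethylsilyl (3S)-4-iodo-3-methylbutanoate (not isolated) | C[Si](C)(C)OC(=O)C[C@H](C)CI | intermediate
10 | (3S)-4-iodo-3-methylbutanoyl chloride (not isolated) | ClC(=O)C[C@H](C)CI | intermediate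
11 | (4R)-4-benzyl-3-[(3S)-4-iodo-3-methylbutanoyl]-1,3-oxazolidin-2-one | O=C1OC[C@@H](Cc2ccccc2)N1C(=O)C[C@H](C)CI | intermediate
12 | {(2S)-4-[(4R)-4-benzyl-2-oxo-1,3-oxazolidin-3-yl]-2-methyl-4-oxobutyl}zinc iodide (not isolated) | O=C1OC[C@@H](Cc2ccccc2)N1C(=O)C[C@H](C)C[Zn]I | intermediate
13 | (4R)-4-benzyl-3-[(3R,5Z,7R)-3,7,11-trimethyl-5-Bpin-dodeca-5,10-dienoyl]-1,3-oxazolidin-2-one | O=C1OC[C@@H](Cc2ccccc2)N1C(=O)C[C@H](C)C/C(B2OC(C)(C)C(C)(C)O2)=C\[C@H](C)CCC=C(C)C | intermediate
14 | furan-3-carbaldehyde | O=Cc1ccoc1 | starting material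
15 | O-trimethylsilyl ether of 16 (not isolated) | O=C1OC[C@@H](Cc2ccccc2)N1C(=O)[C@H]([C@@H](O[Si](C)(C)C)c2ccoc2)[C@H](C)C/C(B2OC(C)(C)C(C)(C)O2)=C\[C@H](C)CCC=C(C)C | intermediate
16 | (4R)-4-benzyl-3-{(2S,3R,5Z,7R)-2-[(R)-furan-3-yl(hydroxy)methyl]-3,7,11-trimethyl-5-Bpin-dodeca-5,10-dienoyl}-1,3-oxazolidin-2-one | O=C1OC[C@@H](Cc2ccccc2)N1C(=O)[C@H]([C@@H](O)c2ccoc2)[C@H](C)C/C(B2OC(C)(C)C(C)(C)O2)=C\[C@H](C)CCC=C(C)C | intermediate
17 | (1R,2R,3R,5Z,7R)-1-(furan-3-yl)-2-(hydroxymethyl)-3,7,11-trimethyl-5-Bpin-dodeca-5,10-dien-1-ol | OC[C@H]([C@@H](O)c1ccoc1)[C@H](C)C/C(B1OC(C)(C)C(C)(C)O1)=C\[C@H](C)CCC=C(C)C | intermediate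
18 | [(2R,3R,5Z,7R)-2-[(R)-furan-3-yl(hydroxy)methyl]-3,7,11-trimethyl-5-Bpin-dodeca-5,10-dien-1-yl] 4-methylbenzenesulfonate | Cc1ccc(cc1)S(=O)(=O)OC[C@H]([C@@H](O)c1ccoc1)[C@H](C)C/C(B1OC(C)(C)C(C)(C)O1)=C\[C@H](C)CCC=C(C)C | intermediate
19 | 5-hydroxy analogue of 20 (lactol, both epimers at the hemiacetal carbon, not isolated) | Cc1ccc(cc1)S(=O)(=O)OC[C@H]([C@@H](O)C1=CC(=O)OC1O)[C@H](C)C/C(B1OC(C)(C)C(C)(C)O1)=C\[C@H](C)CCC=C(C)C | intermediate
20 | 4-[(1R,2R,3R,5Z,7R)-1-hydroxy-3,7,11-trimethyl-5-Bpin-2-(tosyloxymethyl)dodeca-5,10-dien-1-yl]furan-2(5H)-one | Cc1ccc(cc1)S(=O)(=O)OC[C@H]([C@@H](O)C1=CC(=O)OC1)[C@H](C)C/C(B1OC(C)(C)C(C)(C)O1)=C\[C@H](C)CCC=C(C)C | intermediate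
21 | 4-[(2R,3R,4R,6E)-6-[(2R)-2,6-dimethylhept-5-en-1-ylidene]-4-methyl-3-(tosyloxymethyl)oxan-2-yl]furan-2(5H)-one (not isolated) | CC(C)=CCC[C@@H](C)/C=C1\C[C@@H](C)[C@H](COS(=O)(=O)c2ccc(C)cc2)[C@@H](O1)C1=CC(=O)OC1 | intermediate
22 | cyclooctenone lactone: C3 ketone, C7=C8 (cis in ring), C1–H, lactone C11(=O)–O–C10H2 across C1/C8, C2 (R)-6-methylhept-5-en-2-yl, C5 methyl, C6 CH2OTs; C1 S, C2 S, C5 R, C6 S, C1′ R | O=C1C[C@@H](C)[C@H](COS(=O)(=O)c3ccc(C)cc3)/C=C2/COC(=O)[C@H]2[C@@H]1[C@H](C)CCC=C(C)C | intermediate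
23 | lithium C3 alkoxide from 22 (C3 R, not isolated) | [Li+].[O-][C@@H]1C[C@@H](C)[C@H](COS(=O)(=O)c3ccc(C)cc3)/C=C2/COC(=O)[C@H]2[C@@H]1[C@H](C)CCC=C(C)C | intermediate
24 | C3 acetate: as 22 with C3 (R)-CH–OAc in place of the ketone | CC(=O)O[C@@H]1C[C@@H](C)[C@H](COS(=O)(=O)c3ccc(C)cc3)/C=C2/COC(=O)[C@H]2[C@@H]1[C@H](C)CCC=C(C)C | intermediate
25 | potassium dienolate of 24 (C11 enolate, C1=C11 and C7=C8, not isolated) | [K+].CC(=O)O[C@@H]1C[C@@H](C)[C@H](COS(=O)(=O)c3ccc(C)cc3)/C=C2/COC([O-])=C2[C@@H]1[C@H](C)CCC=C(C)C | intermediate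
26 | acetoxycrenulide, CNP0018922.1 (C2 S, C3 R, C5 R, C6 S, C7 S, C1′ R) | CC(=O)O[C@@H]1C[C@@H](C)[C@@H]2C[C@@H]2C2=C(C(=O)OC2)[C@@H]1[C@H](C)CCC=C(C)C | target

**Count and risks**

Total: 12 steps. Longest linear sequence: 11 steps (1 to 26 through steps 1–3 and 5–12); the branch from 7 joins at step 5.

Step 10 (key step). The oxidative C–O coupling of a hindered, trisubstituted alkenylboronate with a secondary alcohol may be outrun by protodeboronation or acetoxylation of the boronate, so that the enol ether never forms. The fallback sets out from 20: ipso-iododeboronation with N-iodosuccinimide in MeCN (retention) should give the (E)-vinyl iodide F1, and an intramolecular Ullmann-type O-vinylation (CuI, 3,4,7,8-tetramethyl-1,10-phenanthroline, Cs2CO3, PhMe, 80 °C) should then close ring A with retention. This comes back to the route at enol ether 21, which is heated as in step 10 to give 22.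

Step 12. The dienolate may attack the neighbouring acetate carbonyl (O to C acetyl transfer) or alkylate at the α-carbon C1 instead of C7. The fallback sets out from ketone 22, which carries no acetate: KN(SiMe3)2 in THF at −78 °C should close the cyclopropane to the keto butenolide F2, Luche reduction (NaBH4, CeCl3·7H2O, MeOH, −40 °C) should reduce the C3 ketone without touching the butenolide to give the alcohol F3, and Ac2O/pyridine/DMAP returns to the route at 26.

Step 11. Hydride delivery may show poor facial selectivity in the flexible eight-membered ring and give mainly the C3 epimer. The fallback sets out from 22: reduction with NaBH4/CeCl3·7H2O and aqueous work-up gives the C3-epimeric alcohol F4, and a Mitsunobu reaction with acetic acid (PPh3, diisopropyl azodicarboxylate, AcOH, PhMe, 0 °C → rt) installs the acetate with inversion, coming back to the route at 24.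

**Further compounds**

F1 | step 10 | 4-[(1R,2R,3R,5E,7R)-1-hydroxy-5-iodo-3,7,11-trimethyl-2-(tosyloxymethyl)dodeca-5,10-dien-1-yl]furan-2(5H)-one | Cc1ccc(cc1)S(=O)(=O)OC[C@H]([C@@H](O)C1=CC(=O)OC1)[C@H](C)C/C(I)=C\[C@H](C)CCC=C(C)C
F2 | step 12 | 3-oxo analogue of 26 (C3 ketone in place of CH–OAc) | O=C1C[C@@H](C)[C@@H]2C[C@@H]2C2=C(C(=O)OC2)[C@@H]1[C@H](C)CCC=C(C)C
F3 | step 12 | 3-O-deacetyl 26 (free C3 hydroxyl, C3 R) | O[C@@H]1C[C@@H](C)[C@@H]2C[C@@H]2C2=C(C(=O)OC2)[C@@H]1[C@H](C)CCC=C(C)C
F4 | step 11 | C3-epimeric alcohol (C3 S) corresponding to 24 without the acetyl group | O[C@H]1C[C@@H](C)[C@H](COS(=O)(=O)c3ccc(C)cc3)/C=C2/COC(=O)[C@H]2[C@@H]1[C@H](C)CCC=C(C)C
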